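(The numbers in the tables are calculated for substances that don't exist.)

At 15.0 h, the last reading of the south-east run, you can already count how much work each catalyst has done, and that count carries you to the flask.

all flasks: partner 1.65 M; free catalyst 82 mM

|  | left-handed substrate | right-handed substrate | protic impurity | remark | time |
|---|---|---|---|---|---|
| east | 0.37 M | 0.37 M | 0.011 M | run made earlier |  |
| north-west | 0.83 M | 0.83 M | 0.011 M | run made earlier |  |
| south-east | 0.55 M | 0.55 M | 0.022 M | run made earlier |  |
| flask | 0.55 M | 0.55 M | 0.0110 M |  | 20 h |

- east (time / h: left-handed substrate / %, right-handed substrate / %, left-handed product / %): 2.00: 45.9, 32.7, 2.6; 6.00: 41.6, 19.7, 11.2; 10.0: 35.8, 10.8, 20.8; 15.0: 29.7, 5.2, 28.6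
- north-west (time / h: left-handed substrate / %, right-handed substrate / %, left-handed product / %): 1.33: 48.5, 43.0, 1.2; 3.00: 47.9, 39.5, 2.9; 6.00: 46.4, 32.7, 5.2; 15.0: 42.9, 22.7, 13.9
- south-east (time / h: left-handed substrate / %, right-handed substrate / %, left-handed product / %): 4.00: 46.6, 31.6, 5.6; 8.00: 42.8, 21.5, 10.7; 12.0: 40.1, 15.9, 16.6; 15.0: 38.2, 13.0, 20.8

(standard deviation of a reading: 0.5 percentage points)

1. part of the left-handed substrate and right-handed substrate charged together that has reacted at 20 h
2. excess of left-handed product over right-handed product in the product at 20 h
3. excess of right-handed substrate over left-handed substrate among what is left of the two at 20 h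

1. Divide the substrate of both hands gone from the readings by the free catalyst charged, which gives the turnover number as used here, a count of substrate gone and not of product made. At that hour the east run stands at 5.87 and the north-west run at 6.96, a factor of 1.19, although c(left-handed substrate) differs by a factor of 2.24, so you read the count mainly from the clock.

2. The south-east run has the flask's substrate charge and twice its protic impurity, yet its count of 6.55 lies between the other two, so you take that count for the flask at that hour.

3. From 8.00 h onward that run's count climbs by 0.251 h⁻¹, and carrying this on to 20 h gives 7.80, or c = 58.2%.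

4. That straight line is the weak link, because from 12.0 h onward the same run climbs more slowly, by 0.215 h⁻¹. With this later slope you commit to 7.62 as the turnover number at 20 h, the substrate reacted per catalyst charged by that time, which makes c = 56.8%.

The forecast says c 56% (52% to 60%), eP 1% (−9% to 11%) and eS −57% (−66% to −48%), on the ground that “After the burst, total turnover is nearly zero order in substrate”. Your count speaks to c only and stands 0.8 percentage points above it.

The flask gives c 57.2%, eP −3.11% and eS −60.5%, each inside the forecast's range.

    free catalyst + left-handed substrate ⇌ catalyst intermediate A (K = 1.20 M⁻¹, k = 39.0 M⁻¹ h⁻¹)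
    free catalyst + right-handed substrate ⇌ catalyst intermediate B (K = 18.0 M⁻¹, k = 120 M⁻¹ h⁻¹)
    partner + catalyst intermediate A → free catalyst + left-handed product (k = 1.10 M⁻¹ h⁻¹)
    partner + catalyst intermediate B → free catalyst + right-handed product (k = 0.380 M⁻¹ h⁻¹)
    left-handed product ⇌ right-handed product (k = 0.130 h⁻¹)
    partner ⇌ dormant form (K = 1.50, k = 0.0410 h⁻¹)
    partner + protic impurity → quenched reagent (k = 86.0 M⁻¹ h⁻¹)

Turned back into a count, the flask's c is 7.68 substrates gone per catalyst charged at 20 h, and that count includes the substrate bound in catalyst intermediate A and catalyst intermediate B, which hold 14.5% and 53.0% of the catalyst at that hour. Now take the neighbour flask, charged with 0.33 M of free catalyst. Your count times that charge asks for 2.51 M of substrate, more than the 1.10 M charged, so the reckoning expects that flask to be close to the end of its substrate. It reaches c = 95.6%.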